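## Structural features

The target, (2S)-2,3-dihydroamentoflavone, joins a 5,7,4'-trihydroxyflavanone (rings A, C and B; unprimed and single-primed atoms) to a 5'',7'',4'''-trihydroxyflavone (double- and triple-primed atoms) through C3' of flavanone ring B and C8'' of flavone ring A. C2 of the flavanone (S) is the only stereocentre. It is benzylic, bonded to O1 and β to the C4 ketone, so it has no stereogenic neighbour, but it is lost by retro-oxa-Michael opening to the chalcone under base or strong Lewis acid. The six phenols, two of them chelated to carbonyl groups (C5–OH, C5''–OH), must be masked during the organometallic steps by groups that leave without conditions able to open ring C. The real difficulty is the crowded C3'–C8'' bond, which sits between the oxygen-bearing carbons C7'' and C8a'', together with the need to set C2 late and deprotect gently. Flavone ring A (C4a'', C5'', C6'', C7'', C8'', C8a'') carries five substituents and keeps hydrogen at C6'', so it is penta-substituted and not fully substituted. Its 5'',7''-dioxygen pattern next to the fusion carbon C4a'' is that of a cyclised acylketene. The key step uses this: C8'' holds the aryl group as an sp3 benzylic carbon on C2 of a 4-pyranone (the future C8a''), and the chain C8''–C7''(=O)–C6''H2–C5''(=O)O-t-Bu closes onto pyranone C3 (the future C4a''), so ring A, its two phenols and the biaryl bond arise without any cross-coupling at C8''.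

## Logic of the disconnections

19 from 18. The six O–CH2Ph bonds are cut. Free phenols would interfere with boron and palladium chemistry, and benzyl ethers can be removed under neutral reductive conditions that cannot open ring C. The gain is full masking of polar groups in every late intermediate. The demand is that hydrogenolysis spares the C2''=C3'' bond and the benzylic C2–O1 bond.

18 from 15 and 17. The C2–C1' bond is cut. It is the bond at the only stereocentre and divides the molecule into two achiral halves. The stereocentre is therefore created in the fragment-joining step and no chiral material is carried earlier. The forward step must deliver the aryl group to the Re face of C2 of an electron-rich chromone under catalyst control, without protodeboronation of the costly partner.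

15 from 14, 17 from 16, 14 from 13, 13 from 12. C–B is traced to C–Br, the benzyl ethers to phenols, and two phenols to methyl ethers. Bromine survives amide bases, acid and heat, and methyl ethers are what the purchasable materials carry and what tolerates the early steps. The methyl-to-benzyl exchange is placed on 12, which has no stereocentre to harm. The demand is complete alkylation of the chelated C5''–OH.

12 from 9. The C4a''–C5'' bond is cut, which opens ring A. This is the strategic cut: it turns the biaryl bond into an ordinary sp3 C–C bond and replaces a hindered biaryl coupling by a ring closure. The forward step must generate the acylketene thermally, enolise toward C8'' and close onto the pyranone carbon and not onto the bromoanisyl ring.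

9 from 5 and 6. The C6''–C7'' bond is cut. Direct malonylation of the benzylic anion of 4 is avoided, because the CH2 of any malonyl half-ester donor is several pK units more acidic than the benzylic C–H and would only protonate the anion. C7'' is instead introduced at the acid oxidation level and extended by the magnesium enolate derived from 6 under nearly neutral conditions. The demand is that 5 is activated before it decarboxylates.

5 from 4. The C7''–C8'' bond is cut to the lateral carbanion of 4 and a one-carbon electrophile. The benzylic CH2 is the only acidic position, so the site of reaction is not in doubt. One equivalent of a hindered amide base is required.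

4 from 3, and 3 from 1 and 2. The ring bond O1''–C8a'' is cut to the 1,3,5-triketone, and the C4a''–C8a'' bond is cut to the terminal carbanion of the dianion of 1 and the ester carbonyl of 2. Both materials are purchasable and already hold the C8''–aryl bond (in 2) and the C2''–aryl bond (in 1). The acylation must outrun proton transfer from the CH2 of 2, and ring closure must be run in acid because base would convert 3 into a resorcinol by aldol condensation.

## Other disconnections considered

Alternative 1: The cut is O1–C2 of flavanone ring C. In the forward sense the free 2'-phenol of alkylidene β-keto ester A1 would add to the benzylic alkene carbon under a bifunctional cinchona-alkaloid thiourea. TsOH would then cleave the tert-butyl ester with decarboxylation in the same pot to give hexa-O-benzyl flavanone A2, which is the same compound as 18.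
- In favour: it is metal-free, the doubly activated alkene is a far stronger acceptor than a 5,7-dialkoxychromone, and no boronic acid is exposed to protodeboronation. On acceptor reactivity it is better than step 10, and because A2 equals 18 its endgame is equal.
- Against: it does not address the C3'–C8'' bond or flavone ring A, so the chosen key step or a hindered cross-coupling is needed anyway. C1' must carry an aldehyde, which costs a formylation, a partner synthesis and a Knoevenagel condensation. The cyclised β-keto ester can reopen by retro-oxa-Michael addition until decarboxylation is complete, and that stage applies hot acid to a compound that already holds the stereocentre.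
- Comparison: in structure, both plans set C2 last on an achiral biaryl flavone. In mechanism, it is hydrogen-bond organocatalysis against ligand-controlled migratory insertion, each catalytic. In step economy, it needs three to four operations from 14 against two. It is kept as the fallback for step 10.

Alternative 2: The cut removes three bonds of the flavone pyranone ring, C8a''–O1'', C4a''–C4'' and O1''–C2''. In the forward sense CsF would unmask the aryne from ortho-silylaryl triflate A3, and the carboxylate oxygen of arylpropiolic acid A4 would add to C8a''. The acyl group would then migrate to the aryl anion at C4a'', and the phenoxide would close onto the ynone to give flavone A5.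
- In favour: three bonds and a ring form in one operation from two fragments, in a reaction class with precedent. On both counts it is better than the chosen key step, which forms one bond by an untested process. The regiochemical bias also points the right way, since a nucleophile adds to an alkoxy-substituted aryne at the carbon remote from the alkoxy group, here C8a''.
- Against: A3 already contains the C3'–C8'' bond, so the hardest bond is pushed back into a cross-coupling at a doubly flanked carbon, followed by halogenation, silylation and triflation of a crowded phenol. The oxygen nucleophile must add next to the bulky aryl group, so steric and electronic biases oppose each other, and early protonation of the aryl anion would stop at the aryl ester. A5 carries four methyl ethers that must go before C2 is set, and its acetal leads to an aldehyde–chalcone endgame.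
- Comparison: in structure, the alternative builds flavone ring C on a finished biaryl, whereas the chosen plan builds ring A on a finished pyranone and takes the biaryl bond from the sp3 carbon of 2. In mechanism, it is polar aryne capture against pericyclic ketene closure. In step economy, the preparation of A3 and the longer endgame make it several steps longer overall, although its key step alone is the more convergent.

Alternative 3: The cut is C8a–O1 of the flavanone. In the forward sense CuI (monovalent copper) with 1,10-phenanthroline and Cs2CO3 would couple the C2 hydroxyl of anti-diol A6 with the ortho aryl bromide (Ullmann-type etherification), closing ring C as flavan-4-ol A7. Oxidation of the C4 carbinol and acid removal of the methoxymethyl ethers would follow.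
- In favour: C2 is set by carbonyl chemistry with strong precedent and cannot be scrambled during ring closure, because at the alcohol oxidation level there is no enone to reopen. The closure is constitutionally unambiguous, since the C4 hydroxyl could only form a four-membered ring. On configurational security of the ring closure it is better than step 10, and the final acid methanolysis is as mild as hydrogenolysis.
- Against: two stereocentres are made to keep one, and an oxidation is added. The aryl bromide is electron-rich and flanked by the side chain, so the coupling needs heat and carbonate base, under which a 1,3-diol with a benzylic carbinol may eliminate or fragment. The diol must also be built on the biaryl flavone by an aldol reaction and a directed reduction.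
- Comparison: in structure, like the chosen plan it leaves the flavone and the biaryl bond to other chemistry. In mechanism, it is copper-mediated C–O bond formation at an sp2 carbon against palladium-mediated C–C bond formation at the stereocentre. In step economy, it needs about five operations from an aryl aldehyde against two from 14.

Key step: step 5

Remark: the C3'–C8'' axis (hydrogen at C2') is taken as freely rotating, so C2 is the only stereo-element, and 5,7-dihydroxy-4H-chromen-4-one is taken as a purchasable compound.

## Route

Step 1
Reactants: 1 1-(4-methoxyphenyl)butane-1,3-dione; 2 methyl 2-(5-bromo-2-methoxyphenyl)acetate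
Product: 3 1-(5-bromo-2-methoxyphenyl)-6-(4-methoxyphenyl)hexane-2,4,6-trione
Conditions: 1 (2.2 equiv), LiN(i-Pr)2 (4.5 equiv), THF, −78 to 0 °C; then 2, −78 to 0 °C; cold 1 M HCl
Reagents that add atoms: none
Why: Claisen-type acylation of a 1,3-diketone dianion, whose terminal (last-formed) carbanion is the most nucleophilic site and attacks the ester carbonyl of 2. The excess dianion takes up the acidic proton of 3 and compensates for partial enolisation of 2; the aryl bromide and methyl ethers are inert at these temperatures.

Step 2
Reactants: 3 1-(5-bromo-2-methoxyphenyl)-6-(4-methoxyphenyl)hexane-2,4,6-trione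
Product: 4 2-[(5-bromo-2-methoxyphenyl)methyl]-6-(4-methoxyphenyl)-4H-pyran-4-one
Conditions: TsOH·H2O (0.2 equiv), PhMe, reflux, Dean–Stark; wash with 1 M NaOH
Reagents that add atoms: none
Why: Acid-catalysed cyclodehydration of a 1,3,5-triketone: the enol oxygen of one outer carbonyl adds to the other (6-exo-trig) and water is lost to give the 4-pyranone. Acid avoids the base-mediated aldol of C8'' onto the aryl ketone, and the base wash removes excess 1.

Step 3
Reactants: 4 2-[(5-bromo-2-methoxyphenyl)methyl]-6-(4-methoxyphenyl)-4H-pyran-4-one
Product: 5 2-(5-bromo-2-methoxyphenyl)-2-[6-(4-methoxyphenyl)-4-oxo-4H-pyran-2-yl]acetic acid (racemic)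
Conditions: LiN(SiMe3)2 (1.2 equiv), THF, −78 °C; CO2 (g), −78 to −20 °C; cold 1 M HCl; kept below 20 °C and used at once
Reagents that add atoms: carbon dioxide, O=C=O
Why: Lateral metalation of a 2-alkyl-4-pyranone: the CH2 is benzylic and vinylogous to the C4 carbonyl, so the amide base removes it selectively and the extended enolate is carboxylated at carbon. The carboxylate is not deprotonated further, and bromine is untouched by an amide base at −78 °C.

Step 4
Reactants: 5 2-(5-bromo-2-methoxyphenyl)-2-[6-(4-methoxyphenyl)-4-oxo-4H-pyran-2-yl]acetic acid; 6 mono-tert-butyl malonate (3-tert-butoxy-3-oxopropanoic acid)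
Product: 9 tert-butyl 4-(5-bromo-2-methoxyphenyl)-4-[6-(4-methoxyphenyl)-4-oxo-4H-pyran-2-yl]-3-oxobutanoate (racemic), via acyl imidazole 7 (not isolated), via acylmalonic half-ester 8 (not isolated)
Conditions: 1,1'-carbonyldiimidazole (1.1 equiv), THF, 0 °C to rt; then Mg(O2CCH2CO2t-Bu)2 [from 6 (2.4 equiv) and Mg(OEt)2 (1.2 equiv), THF], rt; cold 1 M HCl
Reagents that add atoms: none
Why: Masamune–Brooks homologation: the acid is activated as acyl imidazole 7, which is C-acylated by the chelated magnesium enolate of the malonic half-ester, and 8 loses CO2 on acidification to give the β-keto ester. The conditions are near neutral and at room temperature, so the tert-butyl ester is not heated; if 7 eliminates to the ketene, the same nucleophile traps it to the same product.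

Step 5
Reactants: 9 tert-butyl 4-(5-bromo-2-methoxyphenyl)-4-[6-(4-methoxyphenyl)-4-oxo-4H-pyran-2-yl]-3-oxobutanoate
Product: 12 8-(5-bromo-2-methoxyphenyl)-5,7-dihydroxy-2-(4-methoxyphenyl)-4H-chromen-4-one, via acylketene 10 (not isolated), via 4aH-chromene-4,5-dione 11 (not isolated)
Conditions: dry PhMe (0.005 M), reflux (110 °C), 4 Å MS, slow N2 sweep
Reagents that add atoms: none
Why: Proposed new method: above about 100 °C the tert-butyl β-keto ester should lose tert-butanol through its chelated enol, as tert-butyl acetoacetates do, to give acylketene 10, and tautomerisation of the C7'' ketone toward the acidic benzylic C8''–H then gives the dienylketene O=C5''=C6''H–C7''(OH)=C8''(Ar)–C8a''=C4a''H. This should close by a thermal disrotatory six-electron electrocyclisation of the ketene carbon C5'' onto pyranone C4a'', forming the C4a''–C5'' bond and the six-membered carbocycle as dienone 11. Enolisation with loss of the C4a'' hydrogen then gives the aromatic 5,7-dihydroxy ring of 12, so the transient sp3 centre at C4a'' leaves no stereocentre; a stepwise C-acylation of the ketene by the nucleophilic pyranone carbon would give the same bond. The closest known reaction types are acyl transfer from tert-butyl β-keto esters through acylketenes, the electrocyclisation of dienylketenes to phenols (Danheiser benzannulation) and the ketene-mediated Gould–Jacobs and Conrad–Limpach ring closures; none uses a 4-pyranone C2=C3 bond as the third π-component. The selectivity needed is between two π-bonds on C8'', the pyranone C8a''=C4a'' bond and the C1=C6 bond of the bromoanisyl ring, whose closure would give a naphthalene-1,3-diol, so the regiochemistry is not fixed by connectivity alone. The substrate should favour the pyranone because C4a'' is the electron-rich α-carbon of a weakly aromatic vinylogous ester, whereas the only free ortho carbon of the aryl ring is meta to methoxy, ortho to bromine and part of a benzene ring whose aromaticity would have to be broken; the two enol geometries interconvert through the keto form, so the faster closure drains the pool. Dilution holds back dimerisation of 10 and acylation of the phenols of 12, re-addition of tert-butanol only returns 9, and dryness is needed because water would turn 10 into a β-keto acid that decarboxylates.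

Step 6
Reactants: 12 8-(5-bromo-2-methoxyphenyl)-5,7-dihydroxy-2-(4-methoxyphenyl)-4H-chromen-4-one
Product: 13 8-(5-bromo-2-hydroxyphenyl)-5,7-dihydroxy-2-(4-hydroxyphenyl)-4H-chromen-4-one
Conditions: BBr3 (8 equiv), CH2Cl2, −78 °C to rt; MeOH, then H2O
Reagents that add atoms: none
Why: Cleavage of aryl methyl ethers by BBr3 (complexation at oxygen, bromide attack on methyl). 12 has no stereocentre, and the flavone nucleus and the aryl bromide are inert to the reagent.

Step 7
Reactants: 13 8-(5-bromo-2-hydroxyphenyl)-5,7-dihydroxy-2-(4-hydroxyphenyl)-4H-chromen-4-one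
Product: 14 5,7-bis(benzyloxy)-8-[2-(benzyloxy)-5-bromophenyl]-2-[4-(benzyloxy)phenyl]-4H-chromen-4-one
Conditions: BnBr (6 equiv), K2CO3 (8 equiv), tetrabutylammonium iodide (cat.), DMF, 80 °C
Reagents that add atoms: benzyl bromide, BrCc1ccccc1
Why: Williamson ether synthesis on four phenoxides; the chelated C5''–OH is the slowest and is driven by excess reagent and heat. Benzyl is chosen because it survives the weakly acidic aqueous medium of step 10 and leaves under neutral conditions.

Step 8
Reactants: 14 5,7-bis(benzyloxy)-8-[2-(benzyloxy)-5-bromophenyl]-2-[4-(benzyloxy)phenyl]-4H-chromen-4-one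
Product: 15 [4-(benzyloxy)-3-{5,7-bis(benzyloxy)-2-[4-(benzyloxy)phenyl]-4-oxo-4H-chromen-8-yl}phenyl]boronic acid
Conditions: B2(OH)4 (3 equiv), PdCl(2'-amino-1,1'-biphenyl-2-yl)(XPhos) (2 mol %, second-generation XPhos palladacycle), XPhos (4 mol %), KOAc (3 equiv), EtOH–THF, 80 °C
Reagents that add atoms: tetrahydroxydiboron, OB(O)B(O)O
Why: Miyaura-type borylation of an aryl bromide with tetrahydroxydiboron, which gives the boronic acid directly (oxidative addition to zerovalent palladium, acetate-assisted transmetalation, reductive elimination). The C–Br bond has no ortho substituent, and the flavone and benzyl ethers are inert.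

Step 9
Reactants: 16 5,7-dihydroxy-4H-chromen-4-one
Product: 17 5,7-bis(benzyloxy)-4H-chromen-4-one
Conditions: BnBr (3 equiv), K2CO3 (4 equiv), DMF, 80 °C
Reagents that add atoms: benzyl bromide, BrCc1ccccc1
Why: Williamson ether synthesis; heat and excess reagent carry the alkylation through the chelated C5–OH. Protecting C5–OH removes the phenol that could reopen ring C of the later flavanone.

Step 10
Reactants: 15 [4-(benzyloxy)-3-{5,7-bis(benzyloxy)-2-[4-(benzyloxy)phenyl]-4-oxo-4H-chromen-8-yl}phenyl]boronic acid; 17 5,7-bis(benzyloxy)-4H-chromen-4-one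
Product: 18 (2S)-5,7-bis(benzyloxy)-2-{4-(benzyloxy)-3-[5,7-bis(benzyloxy)-2-[4-(benzyloxy)phenyl]-4-oxo-4H-chromen-8-yl]phenyl}-2,3-dihydro-4H-chromen-4-one
Conditions: 17 (2 equiv), Pd(OCOCF3)2 (10 mol %), (R)-t-BuPyOX (12 mol %), NH4PF6 (30 mol %), H2O (5 equiv), ClCH2CH2Cl, 60 °C
Reagents that add atoms: none
Why: Asymmetric conjugate addition of an arylboronic acid to a chromone by a cationic divalent palladium pyridine-oxazoline complex: transmetalation, enantio-determining insertion of C2=C3 into the Pd–aryl bond, and protonolysis of the palladium enolate by water. With the (R)-ligand the tert-butyl group should block the Si face so that the aryl group reaches the Re face of C2 and C2 becomes S; this sense is inferred from the topicity known for cyclic enones with the (S)-ligand and is to be checked by circular dichroism before step 11. The 2-aryl-substituted enone inside 15 is a far poorer acceptor than 17, which is used in excess.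

Step 11
Reactants: 18 (2S)-5,7-bis(benzyloxy)-2-{4-(benzyloxy)-3-[5,7-bis(benzyloxy)-2-[4-(benzyloxy)phenyl]-4-oxo-4H-chromen-8-yl]phenyl}-2,3-dihydro-4H-chromen-4-one
Product: 19 (2S)-5,7-dihydroxy-2-{3-[5,7-dihydroxy-2-(4-hydroxyphenyl)-4-oxo-4H-chromen-8-yl]-4-hydroxyphenyl}-2,3-dihydro-4H-chromen-4-one
Conditions: H2 (1 atm), Pd/C (10 wt % Pd on carbon), THF–MeOH, rt; stopped after six equivalents of H2
Reagents that add atoms: none
Why: Hydrogenolysis of six aryl benzyl ethers over palladium under neutral conditions; aryl O–benzyl bonds should cleave faster than the vinylogous-ester C2''=C3'' bond is reduced or the benzylic C2–O1 bond is hydrogenolysed. Without acid or base, C2 cannot epimerise through the chalcone.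

## Compound list

1 | 1-(4-methoxyphenyl)butane-1,3-dione | COc1ccc(C(=O)CC(C)=O)cc1 | starting material
2 | methyl 2-(5-bromo-2-methoxyphenyl)acetate | COC(=O)Cc1cc(Br)ccc1OC | starting material
3 | 1-(5-bromo-2-methoxyphenyl)-6-(4-methoxyphenyl)hexane-2,4,6-trione | COc1ccc(C(=O)CC(=O)CC(=O)Cc2cc(Br)ccc2OC)cc1 | intermediate
4 | 2-[(5-bromo-2-methoxyphenyl)methyl]-6-(4-methoxyphenyl)-4H-pyran-4-one | COc1ccc(-c2cc(=O)cc(Cc3cc(Br)ccc3OC)o2)cc1 | intermediate
5 | 2-(5-bromo-2-methoxyphenyl)-2-[6-(4-methoxyphenyl)-4-oxo-4H-pyran-2-yl]acetic acid (racemic) | COc1ccc(-c2cc(=O)cc(C(C(=O)O)c3cc(Br)ccc3OC)o2)cc1 | intermediate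
6 | mono-tert-butyl malonate (3-tert-butoxy-3-oxopropanoic acid) | CC(C)(C)OC(=O)CC(=O)O | starting material
7 | 2-[1-(5-bromo-2-methoxyphenyl)-2-(1H-imidazol-1-yl)-2-oxoethyl]-6-(4-methoxyphenyl)-4H-pyran-4-one (racemic, not isolated) | COc1ccc(-c2cc(=O)cc(C(C(=O)n3ccnc3)c3cc(Br)ccc3OC)o2)cc1 | intermediate
8 | 2-[(5-bromo-2-methoxyphenyl)[6-(4-methoxyphenyl)-4-oxo-4H-pyran-2-yl]acetyl]-3-tert-butoxy-3-oxopropanoic acid (magnesium salt in the flask, not isolated) | COc1ccc(-c2cc(=O)cc(C(C(=O)C(C(=O)O)C(=O)OC(C)(C)C)c3cc(Br)ccc3OC)o2)cc1 | intermediate
9 | tert-butyl 4-(5-bromo-2-methoxyphenyl)-4-[6-(4-methoxyphenyl)-4-oxo-4H-pyran-2-yl]-3-oxobutanoate (racemic) | CC(C)(C)OC(=O)CC(=O)C(c1cc(Br)ccc1OC)c1cc(=O)cc(-c2ccc(OC)cc2)o1 | intermediate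
10 | 2-[1-(5-bromo-2-methoxyphenyl)-2,4-dioxobut-3-en-1-yl]-6-(4-methoxyphenyl)-4H-pyran-4-one (acylketene, not isolated) | O=C=CC(=O)C(c1cc(Br)ccc1OC)c1cc(=O)cc(-c2ccc(OC)cc2)o1 | intermediate
11 | 8-(5-bromo-2-methoxyphenyl)-7-hydroxy-2-(4-methoxyphenyl)-4aH-chromene-4,5-dione (not isolated) | COc1ccc(C2=CC(=O)C3C(=O)C=C(O)C(c4cc(Br)ccc4OC)=C3O2)cc1 | intermediate
12 | 8-(5-bromo-2-methoxyphenyl)-5,7-dihydroxy-2-(4-methoxyphenyl)-4H-chromen-4-one | COc1ccc(-c2cc(=O)c3c(O)cc(O)c(-c4cc(Br)ccc4OC)c3o2)cc1 | intermediate
13 | 8-(5-bromo-2-hydroxyphenyl)-5,7-dihydroxy-2-(4-hydroxyphenyl)-4H-chromen-4-one | O=c1cc(-c2ccc(O)cc2)oc2c(-c3cc(Br)ccc3O)c(O)cc(O)c12 | intermediate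
14 | 5,7-bis(benzyloxy)-8-[2-(benzyloxy)-5-bromophenyl]-2-[4-(benzyloxy)phenyl]-4H-chromen-4-one | O=c1cc(-c2ccc(OCc3ccccc3)cc2)oc2c(-c3cc(Br)ccc3OCc3ccccc3)c(OCc3ccccc3)cc(OCc3ccccc3)c12 | intermediate
15 | [4-(benzyloxy)-3-{5,7-bis(benzyloxy)-2-[4-(benzyloxy)phenyl]-4-oxo-4H-chromen-8-yl}phenyl]boronic acid | O=c1cc(-c2ccc(OCc3ccccc3)cc2)oc2c(-c3cc(B(O)O)ccc3OCc3ccccc3)c(OCc3ccccc3)cc(OCc3ccccc3)c12 | intermediate
16 | 5,7-dihydroxy-4H-chromen-4-one | O=c1ccoc2cc(O)cc(O)c12 | starting material
17 | 5,7-bis(benzyloxy)-4H-chromen-4-one | O=c1ccoc2cc(OCc3ccccc3)cc(OCc3ccccc3)c12 | intermediate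
18 | (2S)-5,7-bis(benzyloxy)-2-{4-(benzyloxy)-3-[5,7-bis(benzyloxy)-2-[4-(benzyloxy)phenyl]-4-oxo-4H-chromen-8-yl]phenyl}-2,3-dihydro-4H-chromen-4-one | O=C1C[C@@H](c2ccc(OCc3ccccc3)c(-c3c(OCc4ccccc4)cc(OCc4ccccc4)c4c(=O)cc(-c5ccc(OCc6ccccc6)cc5)oc34)c2)Oc2cc(OCc3ccccc3)cc(OCc3ccccc3)c21 | intermediate
19 | (2S)-5,7-dihydroxy-2-{3-[5,7-dihydroxy-2-(4-hydroxyphenyl)-4-oxo-4H-chromen-8-yl]-4-hydroxyphenyl}-2,3-dihydro-4H-chromen-4-one | O=C1C[C@@H](c2ccc(O)c(-c3c(O)cc(O)c4c(=O)cc(-c5ccc(O)cc5)oc34)c2)Oc2cc(O)cc(O)c21 | target

## Step count and least certain steps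

Total step count: 11. Longest linear sequence: 10 (steps 1 to 8, 10 and 11); step 9 is a one-step branch.

Step 5 (key step, new method). The ketene may be consumed before it closes onto C4a'': by ring closure onto the bromoanisyl ring, by intermolecular acylation, or by hydrolysis and decarboxylation with adventitious water. The desired closure must interrupt the cyclic delocalisation of the pyranone, and nothing comparable has been tested. Fallback by known chemistry, setting out from 17 and returning at 14:
- Racemic conjugate addition of 4-(benzyloxy)phenylboronic acid to 17 (Pd(OCOCF3)2, 2,2'-bipyridine) gives rac-5,7-bis(benzyloxy)-2-[4-(benzyloxy)phenyl]-2,3-dihydro-4H-chromen-4-one F1.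
- Dehydrogenation with DDQ in dioxane gives 5,7-bis(benzyloxy)-2-[4-(benzyloxy)phenyl]-4H-chromen-4-one F2.
- Iodination with iodine and CF3CO2Ag in CH2Cl2, which on 5,7-dialkoxyflavones is directed to C8, gives 5,7-bis(benzyloxy)-2-[4-(benzyloxy)phenyl]-8-iodo-4H-chromen-4-one F3.
- Suzuki–Miyaura coupling of F3 with purchasable [2-(benzyloxy)-5-bromophenyl]boronic acid (Pd(PPh3)4, K2CO3, DMF–H2O, 80 °C), in which the carbon–iodine bond reacts before the carbon–bromine bond, gives 14.

Step 10. Conversion may stall because a 5,7-dialkoxychromone is a weak acceptor, while the electron-rich boronic acid is slowly protodeboronated. Facial selectivity may also fall with so large an aryl group. Fallback, setting out from 14 and returning at 18: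
- Reductive carbonylation of 14 (Pd(OAc)2, di(1-adamantyl)-n-butylphosphine, CO/H2, TMEDA, PhMe, 100 °C) gives 4-(benzyloxy)-3-{5,7-bis(benzyloxy)-2-[4-(benzyloxy)phenyl]-4-oxo-4H-chromen-8-yl}benzaldehyde F4.
- The partner tert-butyl 3-[2,4-bis(benzyloxy)-6-hydroxyphenyl]-3-oxopropanoate F5 is made from purchasable 1-[2,4-bis(benzyloxy)-6-hydroxyphenyl]ethanone by tert-butoxycarbonylation of its dienolate (LiN(SiMe3)2, di-tert-butyl dicarbonate).
- Knoevenagel condensation of F4 with F5 (piperidine, AcOH, PhMe, 4 Å MS) gives tert-butyl 2-[2,4-bis(benzyloxy)-6-hydroxybenzoyl]-3-{4-(benzyloxy)-3-[5,7-bis(benzyloxy)-2-[4-(benzyloxy)phenyl]-4-oxo-4H-chromen-8-yl]phenyl}prop-2-enoate F6.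
- A cinchona-alkaloid thiourea (the pseudoenantiomer leading to 2S) in PhMe at low temperature closes ring C by oxa-Michael addition, and TsOH at 80 °C removes the ester by decarboxylation to give 18.

Step 3 (with step 4). Acid 5 may lose CO2 during work-up or activation, because the carbanion left behind is benzylic and vinylogously stabilised. Fallback, setting out from 4 and returning at 9:
- The lateral anion of 4 (LiN(SiMe3)2, THF, −78 °C) is acetylated with N-methoxy-N-methylacetamide to give 1-(5-bromo-2-methoxyphenyl)-1-[6-(4-methoxyphenyl)-4-oxo-4H-pyran-2-yl]propan-2-one F7.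
- Its dianion (LiN(i-Pr)2, 3 equiv, THF, −78 to −20 °C) is acylated at the terminal methyl carbanion with di-tert-butyl dicarbonate to give 9.

Step 1. Proton transfer from the acidic CH2 of 2 to the dianion may outrun acylation and return both partners. Fallback, setting out from 2 and returning at 3:
- 2 is converted (MeNHOMe·HCl, i-PrMgCl, THF, −20 °C) into 2-(5-bromo-2-methoxyphenyl)-N-methoxy-N-methylacetamide F8, whose α-protons are less acidic.
- Its adduct with the dianion of 1 is a stable chelate that releases 3 only on acidic work-up, so one equivalent of dianion suffices.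

Step 11. Over-reduction may occur: saturation of C2''=C3'' or hydrogenolysis of the benzylic C2–O1 bond, both on the same catalyst that removes the benzyl groups. Fallback, setting out from 18 and returning at 19: non-reductive debenzylation with BCl3 and pentamethylbenzene as cation scavenger in CH2Cl2 at −78 °C, which changes the mechanism from hydrogenolysis to Lewis-acid dealkylation and makes no new intermediate.

## Further compounds

F1 | step 5 | rac-5,7-bis(benzyloxy)-2-[4-(benzyloxy)phenyl]-2,3-dihydro-4H-chromen-4-one | O=C1CC(c2ccc(OCc3ccccc3)cc2)Oc2cc(OCc3ccccc3)cc(OCc3ccccc3)c21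
F2 | step 5 | 5,7-bis(benzyloxy)-2-[4-(benzyloxy)phenyl]-4H-chromen-4-one | O=c1cc(-c2ccc(OCc3ccccc3)cc2)oc2cc(OCc3ccccc3)cc(OCc3ccccc3)c12
F3 | step 5 | 5,7-bis(benzyloxy)-2-[4-(benzyloxy)phenyl]-8-iodo-4H-chromen-4-one | O=c1cc(-c2ccc(OCc3ccccc3)cc2)oc2c(I)c(OCc3ccccc3)cc(OCc3ccccc3)c12
F4 | step 10 | 4-(benzyloxy)-3-{5,7-bis(benzyloxy)-2-[4-(benzyloxy)phenyl]-4-oxo-4H-chromen-8-yl}benzaldehyde | O=Cc1ccc(OCc2ccccc2)c(-c2c(OCc3ccccc3)cc(OCc3ccccc3)c3c(=O)cc(-c4ccc(OCc5ccccc5)cc4)oc23)c1
F5 | step 10 | tert-butyl 3-[2,4-bis(benzyloxy)-6-hydroxyphenyl]-3-oxopropanoate | CC(C)(C)OC(=O)CC(=O)c1c(O)cc(OCc2ccccc2)cc1OCc1ccccc1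
F6 | step 10 | tert-butyl 2-[2,4-bis(benzyloxy)-6-hydroxybenzoyl]-3-{4-(benzyloxy)-3-[5,7-bis(benzyloxy)-2-[4-(benzyloxy)phenyl]-4-oxo-4H-chromen-8-yl]phenyl}prop-2-enoate | CC(C)(C)OC(=O)C(=Cc1ccc(OCc2ccccc2)c(-c2c(OCc3ccccc3)cc(OCc3ccccc3)c3c(=O)cc(-c4ccc(OCc5ccccc5)cc4)oc23)c1)C(=O)c1c(O)cc(OCc2ccccc2)cc1OCc1ccccc1
F7 | step 3 | 1-(5-bromo-2-methoxyphenyl)-1-[6-(4-methoxyphenyl)-4-oxo-4H-pyran-2-yl]propan-2-one | COc1ccc(-c2cc(=O)cc(C(C(C)=O)c3cc(Br)ccc3OC)o2)cc1
F8 | step 1 | 2-(5-bromo-2-methoxyphenyl)-N-methoxy-N-methylacetamide | CON(C)C(=O)Cc1cc(Br)ccc1OC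
F0 | step 11 | none | none
A1 | alternative 1 | tert-butyl 2-[2,4-bis(benzyloxy)-6-hydroxybenzoyl]-3-{4-(benzyloxy)-3-[5,7-bis(benzyloxy)-2-[4-(benzyloxy)phenyl]-4-oxo-4H-chromen-8-yl]phenyl}prop-2-enoate | CC(C)(C)OC(=O)C(=Cc1ccc(OCc2ccccc2)c(-c2c(OCc3ccccc3)cc(OCc3ccccc3)c3c(=O)cc(-c4ccc(OCc5ccccc5)cc4)oc23)c1)C(=O)c1c(O)cc(OCc2ccccc2)cc1OCc1ccccc1
A2 | alternative 1 | (2S)-5,7-bis(benzyloxy)-2-{4-(benzyloxy)-3-[5,7-bis(benzyloxy)-2-[4-(benzyloxy)phenyl]-4-oxo-4H-chromen-8-yl]phenyl}-2,3-dihydro-4H-chromen-4-one | O=C1C[C@@H](c2ccc(OCc3ccccc3)c(-c3c(OCc4ccccc4)cc(OCc4ccccc4)c4c(=O)cc(-c5ccc(OCc6ccccc6)cc5)oc34)c2)Oc2cc(OCc3ccccc3)cc(OCc3ccccc3)c21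
A3 | alternative 2 | 2-[5-(1,3-dioxolan-2-yl)-2-methoxyphenyl]-3,5-dimethoxy-6-(trimethylsilyl)phenyl trifluoromethanesulfonate | COc1cc(OC)c(-c2cc(C3OCCO3)ccc2OC)c(OS(=O)(=O)C(F)(F)F)c1[Si](C)(C)C
A4 | alternative 2 | 3-(4-methoxyphenyl)prop-2-ynoic acid | COc1ccc(C#CC(=O)O)cc1
A5 | alternative 2 | 8-[5-(1,3-dioxolan-2-yl)-2-methoxyphenyl]-5,7-dimethoxy-2-(4-methoxyphenyl)-4H-chromen-4-one | COc1ccc(-c2cc(=O)c3c(OC)cc(OC)c(-c4cc(C5OCCO5)ccc4OC)c3o2)cc1
A6 | alternative 3 | (1S,3S)-1-[2-bromo-4,6-bis(methoxymethoxy)phenyl]-3-{3-[5,7-bis(methoxymethoxy)-2-[4-(methoxymethoxy)phenyl]-4-oxo-4H-chromen-8-yl]-4-(methoxymethoxy)phenyl}propane-1,3-diol | O[C@@H](C[C@H](O)c1ccc(OCOC)c(-c2c(OCOC)cc(OCOC)c3c(=O)cc(-c4ccc(OCOC)cc4)oc23)c1)c1c(Br)cc(OCOC)cc1OCOC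
A7 | alternative 3 | (2S,4S)-2-{3-[5,7-bis(methoxymethoxy)-2-[4-(methoxymethoxy)phenyl]-4-oxo-4H-chromen-8-yl]-4-(methoxymethoxy)phenyl}-5,7-bis(methoxymethoxy)-3,4-dihydro-2H-chromen-4-ol | O[C@H]1C[C@@H](c2ccc(OCOC)c(-c3c(OCOC)cc(OCOC)c4c(=O)cc(-c5ccc(OCOC)cc5)oc34)c2)Oc2cc(OCOC)cc(OCOC)c21
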